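The question is how strongly the rate of making product in the flask answers to the charge of partner at 50% conversion of the substrate.

| setting | ochre | violet | teal | flask |
|---|---|---|---|---|
| substrate | 0.018 M | 0.018 M | 0.0090 M | 0.018 M |
| partner | 0.0144 M | 0.0144 M | 0.0144 M | 0.0144 M |
| free catalyst | 45 µM | 180 µM | 90 µM | 90 µM |
| remark | run made earlier | run made earlier | run made earlier |  |

| run | time / min | product / % |
|---|---|---|
| ochre | 1.33 | 37.9 |
| ochre | 2.50 | 58.3 |
| ochre | 4.00 | 72.2 |
| ochre | 5.00 | 74.6 |
| ochre | 6.00 | 76.5 |
| violet | 0.500 | 52.4 |
| violet | 0.833 | 68.1 |
| violet | 1.50 | 77.2 |
| violet | 3.00 | 80.0 |
| violet | 6.00 | 79.3 |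
| teal | 1.33 | 69.8 |
| teal | 2.50 | 89.9 |
| teal | 4.00 | 97.9 |
| teal | 5.00 | 100.3 |
| teal | 6.00 | 100.2 |

(each reading ± 1 percentage point)

- what has left substrate counts as converted, also if it is not yet product
- no earlier run changes the charge of partner; that part of a forecast is a guess

1. apparent order in partner when 50% of the substrate are converted (percent change of the rate of making product for one percent more partner charged)

Violet levels off near 80.0% of the substrate, with partner charged at 80.0% of it, while teal, with partner in excess, reaches 100.3%. So one partner goes into each product, and partner is the limiting reagent in the flask.

Two extreme versions frame the answer. If the rate ignored partner, the order would be zero. If the rate were proportional to the partner remaining, and each converted substrate had taken one partner, the order would equal the partner leverage, the charge of partner over what that assumption leaves of it at that conversion: 2.67.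

Teal gives a hint of where the flask lies. Treating the product still to come in teal as a first-order decay, the readings give 0.900 /min early and 0.936 /min later, while teal's partner, reckoned at one per product, falls to 43.8% of its charge. My own reckoning therefore puts the flask nearer zero than the leverage.

The forecast says 1.1, within 0.5 to 1.7, and notes: “The partner dependence is therefore weak at high partner and looks saturating.”

The flask gives 0.53, inside that range and lower than the forecast's value.

    substrate + free catalyst ⇌ free catalyst + open intermediate (K = 1.70, k = 250 /M/s)
    free catalyst + open intermediate ⇌ catalyst intermediate (K = 27.0 /M, k = 11000 /M/s)
    partner + catalyst intermediate → free catalyst + product (k = 3300 /M/s)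

That order is 0.197 of the leverage. Catalyst intermediate can either meet partner or fall back to free catalyst and open intermediate, and this falling back supplies part of the flask's answer to partner. The run without it gives an order of 0.29, which is 0.107 of the same leverage.

(The readings were computed with made-up constants; noise was put on by code.)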